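## Retrosynthetic overview

1. The target is opened at the C5–O–C11 oxolane bridge and the C4–OH: both come from one anodic oxy-hydroxylation of a guai-4-ene bearing a tertiary 11-OH.
2. The C11 carbinol (OH, CH2OAc) comes from a cis-fused 12,8-lactone by α-hydroxylation and then hydroxymethylation on the convex face; acetate and tiglate are added last.
3. The lactone comes from a bicyclic cycloheptadienone: α′-alkylation (C7), conjugate methyl addition (C10), hydride reduction and lactonization (C8).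
4. The seven-membered ring is closed by ring-closing metathesis of a cyclopentene carrying a vinyl group (C1) and a vinyl ketone side chain (C6–C9).
5. The cyclopentene comes from (S)-4-silyloxycyclopentenone (only purchased stereocentre, C2) by iodination, Negishi coupling, vinyl addition and enol-triflate methylation. Ring order: five-membered ring (bought), seven-membered ring, lactone, oxolane bridge.

Assumption: guaiane numbering (C1–C15) and the α/β convention of the target (H-1 = α) are used for all intermediates; the silyloxy enone ((S)-enantiomer) and the zinc reagent (0.5 M in THF) are taken as commercial. The route is a proposal; no step has been run.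

## Route

Step 1
Reactants: 1 (S)-4-(tert-butyldimethylsilyloxy)cyclopent-2-en-1-one
Product: 2 (S)-4-(tert-butyldimethylsilyloxy)-2-iodocyclopent-2-en-1-one
Conditions: I2, pyridine, CH2Cl2, 0 °C to rt
Reagents that add atoms: iodine (II)
Why: α-Iodination of the enone by pyridine addition, iodination and elimination (Baylis–Hillman-type α-halogenation) does not touch the silyloxy stereocentre.

Step 2
Reactants: 2 (S)-4-(tert-butyldimethylsilyloxy)-2-iodocyclopent-2-en-1-one; 3 (3-ethoxy-3-oxopropyl)zinc bromide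
Product: 4 ethyl 3-[(3S)-3-(tert-butyldimethylsilyloxy)-5-oxocyclopent-1-en-1-yl]propanoate
Conditions: PdCl2(dppf) (5 mol %), THF/DMF, rt
Reagents that add atoms: none
Why: Negishi cross-coupling of the alkenyl iodide with the zinc homoenolate installs C6–C8 and tolerates enone and ester.

Step 3
Reactants: 4 ethyl 3-[(3S)-3-(tert-butyldimethylsilyloxy)-5-oxocyclopent-1-en-1-yl]propanoate
Product: 6 ethyl 3-[(4S,5S)-4-(tert-butyldimethylsilyloxy)-5-ethenyl-2-(trifluoromethylsulfonyloxy)cyclopent-1-en-1-yl]propanoate, via bromomagnesium enolate 5 (not isolated)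
Conditions: CH2=CHMgBr, CuBr·SMe2 (10 mol %), THF, −78 °C; then Comins' reagent, −78 to 0 °C
Reagents that add atoms: vinylmagnesium bromide (C=C[Mg]Br); Comins' reagent (Clc1ccc(nc1)N(S(=O)(=O)C(F)(F)F)S(=O)(=O)C(F)(F)F)
Why: Copper-catalysed 1,4-addition of the vinyl Grignard reagent occurs anti to the C2 silyloxy group (sets C1, trans), and the regiodefined enolate is O-triflated.

Step 4
Reactants: 6 ethyl 3-[(4S,5S)-4-(tert-butyldimethylsilyloxy)-5-ethenyl-2-(trifluoromethylsulfonyloxy)cyclopent-1-en-1-yl]propanoate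
Product: 7 ethyl 3-[(4S,5S)-4-(tert-butyldimethylsilyloxy)-5-ethenyl-2-methylcyclopent-1-en-1-yl]propanoate
Conditions: MeMgBr, Fe(acac)3 (5 mol %), THF/NMP, −30 °C
Reagents that add atoms: methylmagnesium bromide (C[Mg]Br)
Why: Iron-catalysed Kumada-type coupling of the alkenyl triflate gives the tetrasubstituted C4=C5 alkene faster than the Grignard reagent attacks the ester.

Step 5
Reactants: 7 ethyl 3-[(4S,5S)-4-(tert-butyldimethylsilyloxy)-5-ethenyl-2-methylcyclopent-1-en-1-yl]propanoate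
Product: 9 5-[(4S,5S)-4-(tert-butyldimethylsilyloxy)-5-ethenyl-2-methylcyclopent-1-en-1-yl]pent-1-en-3-one, via Weinreb amide 8 (not isolated)
Conditions: MeNHOMe·HCl, i-PrMgCl, THF, −20 °C; then CH2=CHMgBr, 0 °C; cold 1 M HCl
Reagents that add atoms: vinylmagnesium bromide (C=C[Mg]Br); N,O-dimethylhydroxylamine hydrochloride (CNOC.Cl; amide of 8 only, lost in the second stage)
Why: Weinreb ketone synthesis in one pot: the chelated tetrahedral intermediate stops vinyl Grignard addition at the vinyl ketone.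

Step 6
Reactants: 9 5-[(4S,5S)-4-(tert-butyldimethylsilyloxy)-5-ethenyl-2-methylcyclopent-1-en-1-yl]pent-1-en-3-one
Product: 10 (3S,3aS)-3-(tert-butyldimethylsilyloxy)-1-methyl-3,3a,7,8-tetrahydroazulen-6(2H)-one
Conditions: second-generation Grubbs catalyst (5 mol %), CH2Cl2 (5 mM), 40 °C
Reagents that add atoms: none
Why: Ring-closing metathesis of the two monosubstituted alkenes closes the seven-membered enone (C9=C10), and the tetrasubstituted alkene is inert.

Step 7
Reactants: 10 (3S,3aS)-3-(tert-butyldimethylsilyloxy)-1-methyl-3,3a,7,8-tetrahydroazulen-6(2H)-one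
Product: 11 methyl 2-[(3S,3aS)-3-(tert-butyldimethylsilyloxy)-1-methyl-6-oxo-2,3,3a,6,7,8-hexahydroazulen-7-yl]acetate (C7 epimers)
Conditions: LiN(i-Pr)2, THF, −78 °C; BrCH2CO2Me, DMPU, −78 to −40 °C
Reagents that add atoms: methyl bromoacetate (COC(=O)CBr)
Why: Kinetic α′-deprotonation of the enone (C7 is the only α′ site) and SN2 alkylation attach C11–C12; the C7 configuration is adjusted in step 8.

Step 8
Reactants: 11 methyl 2-[(3S,3aS)-3-(tert-butyldimethylsilyloxy)-1-methyl-6-oxo-2,3,3a,6,7,8-hexahydroazulen-7-yl]acetate (C7 epimers)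
Product: 13 methyl 2-[(3S,3aS,4R,7R)-3-(tert-butyldimethylsilyloxy)-1,4-dimethyl-6-oxo-2,3,3a,4,5,6,7,8-octahydroazulen-7-yl]acetate, via trimethylsilyl enol ether 12 (not isolated)
Conditions: MeMgBr, CuBr·SMe2 (10 mol %), TMSCl, THF, −78 °C; 1 M HCl; then DBU (0.2 equiv), toluene, rt
Reagents that add atoms: methylmagnesium bromide (C[Mg]Br); chlorotrimethylsilane (C[Si](C)(C)Cl; silyl group of 12 only, lost on hydrolysis)
Why: Copper-catalysed conjugate addition of methyl anti to the C1–C2 bond (γ-substituent control in a cycloalkenone) sets C10 (α-methyl), and base equilibration of the α-keto centre C7 is expected to favour the 7,10-trans isomer (menthone-type preference).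

Step 9
Reactants: 13 methyl 2-[(3S,3aS,4R,7R)-3-(tert-butyldimethylsilyloxy)-1,4-dimethyl-6-oxo-2,3,3a,4,5,6,7,8-octahydroazulen-7-yl]acetate
Product: 15 2α-hydroxy-13-nor-1αH,7αH,10βH-guai-4-en-12,8β-olide, via silyl-protected lactone 14 (not isolated)
Conditions: LiBH(s-Bu)3, THF, −78 to 0 °C; then HCl (1% in MeOH), rt
Reagents that add atoms: none
Why: The bulky hydride attacks the ketone anti to the C7 side chain (cis alcohol, reinforced by the trans-directing 10-methyl), the alkoxide lactonizes onto the cis ester, and acidic methanol removes the silyl ether.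

Step 10
Reactants: 15 2α-hydroxy-13-nor-1αH,7αH,10βH-guai-4-en-12,8β-olide
Product: 16 (11R)-2α,11-dihydroxy-13-nor-1αH,7αH,10βH-guai-4-en-12,8β-olide
Conditions: KN(SiMe3)2 (2.2 equiv), THF, −78 °C; 2-(phenylsulfonyl)-3-phenyloxaziridine; aq. NH4Cl
Reagents that add atoms: 2-(phenylsulfonyl)-3-phenyloxaziridine (O=S(=O)(N1OC1c1ccccc1)c1ccccc1)
Why: Davis α-hydroxylation of the lactone enolate from the convex face; the C11 configuration formed here is irrelevant because step 11 re-sets it.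

Step 11
Reactants: 16 (11R)-2α,11-dihydroxy-13-nor-1αH,7αH,10βH-guai-4-en-12,8β-olide
Product: 17 (11R)-2α,11,13-trihydroxy-1αH,7αH,10βH-guai-4-en-12,8β-olide
Conditions: LiN(i-Pr)2 (3.3 equiv), THF, −78 to −30 °C; HCHO (gas), −78 °C; aq. NH4Cl
Reagents that add atoms: formaldehyde (C=O)
Why: Aldol addition of the α-alkoxide enolate (dianion of the α-hydroxy lactone) to formaldehyde on the convex face of the cis-fused lactone puts CH2OH on the H-7 side and the 11-OH on the C6 side, as the bridge requires.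

Step 12
Reactants: 17 (11R)-2α,11,13-trihydroxy-1αH,7αH,10βH-guai-4-en-12,8β-olide
Product: 18 (11R)-13-acetoxy-2α,11-dihydroxy-1αH,7αH,10βH-guai-4-en-12,8β-olide
Conditions: AcCl (1.05 equiv), 2,4,6-collidine, CH2Cl2, −78 °C
Reagents that add atoms: acetyl chloride (CC(Cl)=O)
Why: Chemoselective acylation of the primary alcohol over the secondary and tertiary hydroxyls at low temperature.

Step 13
Reactants: 18 (11R)-13-acetoxy-2α,11-dihydroxy-1αH,7αH,10βH-guai-4-en-12,8β-olide
Product: 19 (11R)-13-acetoxy-11-hydroxy-2α-[(E)-2-methylbut-2-enoyloxy]-1αH,7αH,10βH-guai-4-en-12,8β-olide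
Conditions: tigloyl chloride, pyridine, DMAP (cat.), CH2Cl2, 0 °C to rt
Reagents that add atoms: tigloyl chloride (C/C=C(\C)C(Cl)=O)
Why: DMAP-catalysed acylation of the secondary C2 alcohol; the tertiary α-hydroxy lactone OH does not react.

Step 14
Reactants: 19 (11R)-13-acetoxy-11-hydroxy-2α-[(E)-2-methylbut-2-enoyloxy]-1αH,7αH,10βH-guai-4-en-12,8β-olide
Product: 20 13-acetoxy-5β,11-epoxy-4α-hydroxy-2α-[(E)-2-methylbut-2-enoyloxy]-1αH,7αH,10βH-guaian-12,8β-olide (CNP0112086.1)
Conditions: RVC anode/Pt cathode, undivided cell, constant current (2.2 F/mol), (2,4-Br2C6H3)3N (10 mol %), n-Bu4NBF4, 2,6-lutidine, MeCN/H2O 9:1, rt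
Reagents that add atoms: water (O)
Why: Proposed new method: mediated anodic one-electron oxidation of the electron-rich tetrasubstituted C4=C5 alkene gives a radical cation that the tethered tertiary 11-OH traps 5-exo at C5 from the β face (the only face the C7 tether reaches), the tertiary C4 radical is oxidized to a cation that water captures anti to the new C5–O bond (α face, assisted by the neighbouring 2α-ester carbonyl) while protons are reduced to H2 at the cathode, so the oxolane bridge and both C4/C5 stereocentres form together; the closest known reactions are anodic olefin couplings of enol-ether radical cations with alcohol nucleophiles and electrochemical dioxygenation of styrenes, neither shown for an unactivated tetrasubstituted alkene with a tertiary alcohol.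

## Compound list

1 | (S)-4-(tert-butyldimethylsilyloxy)cyclopent-2-en-1-one | CC(C)(C)[Si](C)(C)O[C@H]1CC(=O)C=C1 | starting material
2 | (S)-4-(tert-butyldimethylsilyloxy)-2-iodocyclopent-2-en-1-one | CC(C)(C)[Si](C)(C)O[C@H]1CC(=O)C(I)=C1 | intermediate
3 | (3-ethoxy-3-oxopropyl)zinc bromide | CCOC(=O)CC[Zn]Br | starting material
4 | ethyl 3-[(3S)-3-(tert-butyldimethylsilyloxy)-5-oxocyclopent-1-en-1-yl]propanoate | CC(C)(C)[Si](C)(C)O[C@H]1CC(=O)C(CCC(=O)OCC)=C1 | intermediate
5 | bromomagnesium enolate of the trans vinyl 1,4-adduct of 4 (not isolated) | CC(C)(C)[Si](C)(C)O[C@H]1CC(O[Mg]Br)=C(CCC(=O)OCC)[C@@H]1C=C | intermediate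
6 | ethyl 3-[(4S,5S)-4-(tert-butyldimethylsilyloxy)-5-ethenyl-2-(trifluoromethylsulfonyloxy)cyclopent-1-en-1-yl]propanoate | CC(C)(C)[Si](C)(C)O[C@H]1CC(OS(=O)(=O)C(F)(F)F)=C(CCC(=O)OCC)[C@@H]1C=C | intermediate
7 | ethyl 3-[(4S,5S)-4-(tert-butyldimethylsilyloxy)-5-ethenyl-2-methylcyclopent-1-en-1-yl]propanoate | CC(C)(C)[Si](C)(C)O[C@H]1CC(C)=C(CCC(=O)OCC)[C@@H]1C=C | intermediate
8 | N-methoxy-N-methyl amide corresponding to ester 7 (not isolated) | CC(C)(C)[Si](C)(C)O[C@H]1CC(C)=C(CCC(=O)N(C)OC)[C@@H]1C=C | intermediate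
9 | 5-[(4S,5S)-4-(tert-butyldimethylsilyloxy)-5-ethenyl-2-methylcyclopent-1-en-1-yl]pent-1-en-3-one | CC(C)(C)[Si](C)(C)O[C@H]1CC(C)=C(CCC(=O)C=C)[C@@H]1C=C | intermediate
10 | (3S,3aS)-3-(tert-butyldimethylsilyloxy)-1-methyl-3,3a,7,8-tetrahydroazulen-6(2H)-one (guaiane: 2α-OTBS, 1α-H, 4-ene, 9-ene, 8-one) | CC(C)(C)[Si](C)(C)O[C@H]1CC(C)=C2CCC(=O)C=C[C@H]12 | intermediate
11 | methyl 2-[(3S,3aS)-3-(tert-butyldimethylsilyloxy)-1-methyl-6-oxo-2,3,3a,6,7,8-hexahydroazulen-7-yl]acetate (C7 epimers) | CC(C)(C)[Si](C)(C)O[C@H]1CC(C)=C2CC(CC(=O)OC)C(=O)C=C[C@H]12 | intermediate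
12 | trimethylsilyl enol ether (C8–OTMS, C8=C9) of the 10α-methyl adduct (not isolated) | CC(C)(C)[Si](C)(C)O[C@H]1CC(C)=C2CC(CC(=O)OC)C(O[Si](C)(C)C)=C[C@@H](C)[C@H]12 | intermediate
13 | methyl 2-[(3S,3aS,4R,7R)-3-(tert-butyldimethylsilyloxy)-1,4-dimethyl-6-oxo-2,3,3a,4,5,6,7,8-octahydroazulen-7-yl]acetate (guaiane: 7β side chain, 10α-methyl) | CC(C)(C)[Si](C)(C)O[C@H]1CC(C)=C2C[C@H](CC(=O)OC)C(=O)C[C@@H](C)[C@H]12 | intermediate
14 | 2α-(tert-butyldimethylsilyloxy)-13-nor-1αH,7αH,10βH-guai-4-en-12,8β-olide (not isolated) | CC(C)(C)[Si](C)(C)O[C@H]1CC(C)=C2C[C@H]3[C@@H](C[C@@H](C)[C@H]12)OC(=O)C3 | intermediate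
15 | 2α-hydroxy-13-nor-1αH,7αH,10βH-guai-4-en-12,8β-olide | O[C@H]1CC(C)=C2C[C@H]3[C@@H](C[C@@H](C)[C@H]12)OC(=O)C3 | intermediate
16 | (11R)-2α,11-dihydroxy-13-nor-1αH,7αH,10βH-guai-4-en-12,8β-olide (11-OH on the H-7 face) | O[C@H]1CC(C)=C2C[C@H]3[C@@H](C[C@@H](C)[C@H]12)OC(=O)[C@@H]3O | intermediate
17 | (11R)-2α,11,13-trihydroxy-1αH,7αH,10βH-guai-4-en-12,8β-olide (11-OH on the C6 face) | O[C@H]1CC(C)=C2C[C@H]3[C@@H](C[C@@H](C)[C@H]12)OC(=O)[C@@]3(CO)O | intermediate
18 | (11R)-13-acetoxy-2α,11-dihydroxy-1αH,7αH,10βH-guai-4-en-12,8β-olide | O[C@H]1CC(C)=C2C[C@H]3[C@@H](C[C@@H](C)[C@H]12)OC(=O)[C@@]3(COC(C)=O)O | intermediate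
19 | (11R)-13-acetoxy-11-hydroxy-2α-[(E)-2-methylbut-2-enoyloxy]-1αH,7αH,10βH-guai-4-en-12,8β-olide | C/C=C(\C)C(=O)O[C@H]1CC(C)=C2C[C@H]3[C@@H](C[C@@H](C)[C@H]12)OC(=O)[C@@]3(COC(C)=O)O | intermediate
20 | 13-acetoxy-5β,11-epoxy-4α-hydroxy-2α-[(E)-2-methylbut-2-enoyloxy]-1αH,7αH,10βH-guaian-12,8β-olide (CNP0112086.1) | C/C=C(\C)C(=O)O[C@H]1C[C@@](C)(O)[C@@]23C[C@H]4[C@@H](C[C@@H](C)[C@H]12)OC(=O)[C@@]4(COC(C)=O)O3 | target

## Step count and weak points

Total steps: 14. Longest linear sequence: 14 steps (from 1).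

Steps most likely to fail:

Step 14 (the proposed new step). The radical cation may lose an allylic proton or be trapped by water before the 11-OH closes, and the facial course at C4 is untested. The fallback uses known chemistry and sets out from 18. VO(acac)2/t-BuOOH, directed by the homoallylic 2α-OH, gives 13-acetoxy-4α,5α-epoxy-2α,11-dihydroxy-1αH,7αH,10βH-guaian-12,8β-olide F1. Catalytic camphorsulfonic acid in CH2Cl2 then opens the epoxide at C5 with the 11-OH (5-exo, inversion) to give 13-acetoxy-5β,11-epoxy-2α,4α-dihydroxy-1αH,7αH,10βH-guaian-12,8β-olide F2. Tigloyl chloride/DMAP acylates its only secondary hydroxyl and the route is rejoined at 20.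

Step 8 (and step 9, which inherits its result). The configuration at C7 rests on a thermodynamic preference that is only argued by analogy; this is the weakest stereochemical link in the route. If the 7,10-trans ketone does not dominate, the lactone would be built on the wrong face. The fallback sets out from 10 and forces the lactone from the C8 oxygen. MeMgBr/CuBr·SMe2/TMSCl and dilute HCl give (3S,3aS,4R)-3-(tert-butyldimethylsilyloxy)-1,4-dimethyl-3,3a,4,5,7,8-hexahydroazulen-6(2H)-one F3. LiBH(s-Bu)3 gives the 8β-alcohol F4 (equatorial attack, trans to the 10-methyl as with 3-alkylcycloalkanones). Glyoxylic acid chloride tosylhydrazone with PhNMe2 then Et3N gives the 8β-diazoacetate F5. Rh2(OAc)4-catalysed 1,5 C–H insertion into the cis C7–H closes the cis-fused γ-lactone; insertion at C9 is a possible competitor. The route is rejoined at 14, which is desilylated as in step 9.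

Step 11. A trianion must react cleanly with gaseous formaldehyde, and the convex-face attack is assumed. The fallback sets out from 16 and replaces the lithium enediolate by a Lewis-acid Mukaiyama aldol. TMSCl/Et3N gives the 2,11-bis(trimethylsilyl) ether F6. LiN(i-Pr)2/TMSCl gives the silyl ketene acetal F7. Sc(OTf)3-catalysed addition to aqueous formaldehyde on the convex face, followed by dilute HCl, returns to the route at 17.

Further compounds
F1 | step 14 | 13-acetoxy-4α,5α-epoxy-2α,11-dihydroxy-1αH,7αH,10βH-guaian-12,8β-olide | O[C@H]1C[C@@]2(C)O[C@]23C[C@H]4[C@@H](C[C@@H](C)[C@H]13)OC(=O)[C@@]4(COC(C)=O)O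
F2 | step 14 | 13-acetoxy-5β,11-epoxy-2α,4α-dihydroxy-1αH,7αH,10βH-guaian-12,8β-olide | O[C@H]1C[C@@](C)(O)[C@@]23C[C@H]4[C@@H](C[C@@H](C)[C@H]12)OC(=O)[C@@]4(COC(C)=O)O3
F3 | step 8 | (3S,3aS,4R)-3-(tert-butyldimethylsilyloxy)-1,4-dimethyl-3,3a,4,5,7,8-hexahydroazulen-6(2H)-one | CC(C)(C)[Si](C)(C)O[C@H]1CC(C)=C2CCC(=O)C[C@@H](C)[C@H]12
F4 | step 8 | (3S,3aS,4R,6S)-3-(tert-butyldimethylsilyloxy)-1,4-dimethyl-2,3,3a,4,5,6,7,8-octahydroazulen-6-ol (guaiane: 8β-OH) | CC(C)(C)[Si](C)(C)O[C@H]1CC(C)=C2CC[C@H](O)C[C@@H](C)[C@H]12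
F5 | step 8 | diazoacetate ester of F4 | CC(C)(C)[Si](C)(C)O[C@H]1CC(C)=C2CC[C@H](OC(=O)C=[N+]=[N-])C[C@@H](C)[C@H]12
F6 | step 11 | 2,11-bis(trimethylsilyl) ether of 16 | C[Si](C)(C)O[C@H]1CC(C)=C2C[C@H]3[C@@H](C[C@@H](C)[C@H]12)OC(=O)[C@@H]3O[Si](C)(C)C
F7 | step 11 | trimethylsilyl ketene acetal of F6 | C[Si](C)(C)O[C@H]1CC(C)=C2C[C@H]3[C@@H](C[C@@H](C)[C@H]12)OC(O[Si](C)(C)C)=C3O[Si](C)(C)C
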